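The constants of the steps are not given, so what the new flasks will do has to be read from the south and east runs.

| setting | south | east | teal | blue | amber |
|---|---|---|---|---|---|
| G | 26 mM | 26 mM | 26 mM | 26 mM | 26 mM |
| L | 0.60 equiv | 0.60 equiv | 0.600 equiv | 0.600 equiv | 0.600 equiv |
| J | 0.029 mol% | 0.23 mol% | 0.02 mol% | 0.18 mol% | 0.06 mol% |
| remark | run made earlier | run made earlier |  |  |  |
| time |  |  | 4.0 h | 4.0 h | 4.0 h |

| run | time / h | G / % | E / % | Z / % | X / % |
|---|---|---|---|---|---|
| south | 0.250 | 95.3 | 1.2 | 0 | 3.3 |
| south | 0.667 | 89.0 | 0 | 0.3 | 11.0 |
| south | 1.33 | 78.4 | 0.1 | 0 | 21.3 |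
| south | 2.00 | 69.6 | 0.3 | 0.1 | 30.8 |
| south | 3.00 | 58.9 | 0 | 0.2 | 40.9 |
| east | 0.250 | 70.3 | 0.2 | 0 | 30.1 |
| east | 0.667 | 42.9 | 0 | 0.1 | 55.2 |
| east | 1.33 | 39.2 | 0 | 0.1 | 60.0 |
| east | 2.00 | 38.9 | 0 | 0.7 | 59.3 |
| east | 3.00 | 39.9 | 0 | 0 | 60.1 |

(each reading ± 0.5 percentage points)

- which of these there is most of at the end, counted by the G in it, teal (E / G / X / Z)
- which of these there is most of at the end, counted by the G in it, blue (E / G / X / Z)
- which of these there is most of at the end, counted by the G in it, amber (E / G / X / Z)
- final amount of the leader among these, as a percentage of the G charged, in teal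
- final amount of the leader among these, as a percentage of the G charged, in blue
- final amount of the leader among these, as a percentage of the G charged, in amber

- steps thought possible: G + J <-> Z; Z <-> E + Q; L + E <-> D; D -> J + X

The readings form a ladder of time scales, read here from the quick end. On the first rung stand the forms of the enzyme: Z and E can hold no more G than the J charged, 0.23 mol% in east, and the readings scatter by 0.5 percentage points, so these readings do not tell those forms from zero. South's X already stands at 3.3% after 0.250 h, and no lag can be read. On the next rung L is consumed, and this pace follows J. East gives X 30.1% at 0.250 h and south gives 30.8% at 2.00 h, while their products of loading and time stand in the ratio 1.01. With G and L charged alike in these two runs, time is therefore taken to count through that product. East's X levels at 60.0% beside 0.60 equiv of L, and the steps use one L for each X, so L is read as the limiting reagent. On the last rung, any loss of X, the east readings show nothing: east still reads 60.1% at 3.00 h.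

With G and L charged as in those runs, a new flask is then placed by one number, the exposure ratio, which is its loading of J times its time over the same product at east's third reading. For amber this ratio is 0.785, between east's second reading at 0.502 and its third, so my reckoning puts amber's X between 55.2% and 60.0%, with X leading. Blue's ratio is 2.35, past the third reading, so my reckoning puts blue's X at the level of 60.0%. Teal's ratio is 0.262, short of the level, and needs south. Teal's product is 0.920 of the product at south's last reading, so a first answer is X 37.6%. That answer lies between south's last two readings, where the rate has fallen, so the second round steps back from the last reading along their slope and gives X 38.5%, leaving G 61.5%.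

The forecast also holds that “progress depends on J × time”. It gives teal G at 61.5% (from 59% to 65%), blue X at 60% (from 59% to 60.8%) and amber X at 59% (from 57% to 60.3%).

Teal ends with G at 61.1%, blue with X at 60.0% and amber with X at 59.7%.

    G + J ⇌ Z (K = 48.0 L mol⁻¹, k = 5.00 × 10⁵ L mol⁻¹ min⁻¹)
    Z ⇌ E + Q (K = 0.120 M, k = 26.0 min⁻¹)
    L + E ⇌ D (K = 30.0 L mol⁻¹, k = 54000 L mol⁻¹ min⁻¹)
    D → J + X (k = 110 min⁻¹)

At an exposure ratio of 0.785, amber has 0.43% of its L free at 4.00 h, less than the 40% of its G. The neighbour of blue charged with 0.360 equiv of L keeps blue's loading and time, hence blue's ratio of 2.35, and it ends with 0% of its L free and X at 36.0%.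

Readings and results are calculated with made-up constants; noise was put on by code.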